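Remark: locants are atisane-type and are defined in the first section. The configuration read from the SMILES (5S,8S,9S,10S,12R,14S in these locants) is taken as correct, and it calls for (S)-carvone.

## The problem

Crotobarin (28) is a 3,4-seco-atisane built around the bond C8–C9. A δ-lactone (O–C9, C10, C1, C2, C3), cyclohexane ring B (C5–C10) and a bicyclo[2.2.2]octane (bridgeheads C8 and C12; bridges C9–C11, C14–C13 and C15–C16) are fused there. C10 carries methyl C20, C5 an isopropenyl group (C4, C18, C19), C14 an acetate, and C15(=O)–C16(=C17H2) is an α-methylene ketone.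

The hard part is the run of three contiguous fully substituted carbons: C8 (quaternary bridgehead), C9 (tertiary lactone oxygen) and C10 (quaternary). The bond C8–C9 has to be made inside a bridged system.

Of the six stereocentres, C8 and C12 are locked to each other by the bicycle. They must be correlated with C9, with C14 on one side (acetate syn to the C15–C16 bridge) and with the C5/C10 pair on the other (C1 chain trans to isopropenyl, C20 cis). No single centre controls all the others through bonds, so a relay through a ring-forming step is needed.

The α-methylene ketone is a Michael acceptor and should appear last. The C14 acetate is β to the C15 ketone and survives only because C8 has no hydrogen, so a C14 oxygen cannot be carried through enolate chemistry at C8. The isopropenyl group and any other 1,1-disubstituted alkene must be told apart in every oxidation step.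

The feature that opens the problem is the carbocycle C8–C15–C16–C12–C13–C14 of the bicyclooctane. It has the carbon and oxidation pattern of carvone: C15 is the carbonyl, C16 carries the one-carbon substituent C17, C14 carries a two-carbon oxygenated unit that an isopropenyl group can become, and C8 is the α′-carbon. C8 and C12 are its 1,4-positions, the termini of carvone's cross-conjugated dienol. The remaining bridge C9–C11 is the carbon pair of an exocyclic enol lactone (C9 bears the lactone oxygen and C10; C11 is CH2), held to C8 by the four ring B atoms C7–C6–C5–C10.

## Retrosynthesis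

**28 ⇒ 26.** No skeletal bond is cut; the C16=C17 double bond is taken back to a C16 methyl group (26, via silyl enol ether 27). The α-methylene ketone would not survive ozone or a phosphorus ylide, so it is made last. C15 has one α-hydrogen only (C8 is quaternary), and only the methyl hydrogens can be lost because C12 is a bridgehead. The forward step has to enolise C15 in the presence of a lactone and an acetate.

**26 ⇒ 25 ⇒ 22.** Two functional-group changes are taken back. The C5 isopropenyl group becomes an acetyl group (25, Wittig), and the C14 acetate becomes an isopropenyl group (22, Criegee rearrangement with retention).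
- The acetate cannot be present earlier: with a hydrogen or a double bond at C8, a C14 oxygen is β-eliminated or ionised. A carbon substituent that is excised later is the safe placeholder, and the isopropenyl group of carvone is exactly that.
- The C5 isopropenyl group must be absent while ozone is used and while the diene of the key step is in the molecule. It would be cleaved by ozone, and it would be a better-placed dienophile (three-atom tether). As a methyl ketone it is inert to both.
- An equatorial acetyl group on ring B is the stable epimer, so any loss of configuration at C5 should be corrected by base once ring B exists.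
- The cost is one ozonolysis (step 6) and one methylenation (step 11).

**22 ⇒ 21 ⇒ 20 ⇒ 19 (key).** Bonds C8–C9 and C11–C12 are cut together (retro-Diels–Alder after re-forming enol ether 21). This removes ring B and two of the three bridges in one operation and leaves a monocyclic carvone ring. Cutting the C15–C16 or C13–C14 bridge instead (alkylation, aldol or radical closure) would leave C8–C9, the most hindered bond, for a stepwise process and would not use the oxygen at C9. The precursor, dienol ether 20, has three stereocentres (C14, C5, C10) instead of six and no bridged ring; it comes from dienone 19 by delivery of hydride to C7. The forward reaction must pair a 2-silyloxydiene with an unactivated 1,1-disubstituted enol lactone against the electronic bias of the diene, which the four-atom tether has to enforce, and must choose one of four diastereomeric transition states.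

**19 ⇒ 15 + 14.** The C7=C8 double bond is cut (aldol condensation). Union by alkylation of the carvone enolate would need strong base a second time to make the diene, which the enol lactone and the ketone of the tether would not tolerate. The alkylidene ketone gives the same dienol ether under neutral conditions. The precursors are commercial (S)-carvone (15) and aldehyde 14, which carries the C5/C10 pair and the dienophile.

**14 ⇒ 13 ⇒ 11.** The enol lactone bond O–C9 is cut to the 5-alkynoic acid 13 (6-exo-dig cycloisomerisation), and the acetyl group of 13 is taken back to the isopropenyl group of 11 (ozonolysis). Cycloisomerisation is preferred to enol lactonisation of a keto acid because it is neutral and regiospecific. The ozonolysis is placed here because 11 has no other reactive alkene and meets no strong base before ring B is formed.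

**11 ⇒ 9 ⇒ 8 ⇒ 7.** The alkyne C9≡C11 and the aldehyde C7 are joined back into a ring (bond C7–C11; Eschenmoser–Tanabe fragmentation of epoxy ketone 9, from enone 8 and ketone 7). Building the acyclic C5/C10 pair directly would need acyclic stereocontrol over a quaternary centre. A cyclohexanone lets both centres be set by conjugate addition and enolate trapping, and it is then opened with all six ring carbons kept (C9, C10, C5, C6, C7, C11).

**7 ⇒ 4 + 5 ⇒ 1 + 2.** The bonds C10–C1 (Mukaiyama–Michael) and C5–C4 (conjugate addition) are cut, leading to 2-methylcyclohex-2-en-1-one (1), isopropenylmagnesium bromide (2) and methyl acrylate (5). The methyl group is already in the enone, so the chain enters second and trans to the isopropenyl group, which is the relative configuration of 28.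

## Roads not taken

Alternative 1: The most obvious plan cuts the same two bonds, C8–C9 and C11–C12, but in an arene-derived ring. A 2-alkylphenol is oxidatively dearomatised to the masked ortho-benzoquinone A1, which undergoes an intramolecular Diels–Alder reaction with a tethered vinyl group. The cycloaddition is electronically matched and closes ring B and the bicycle at once. It is not chosen for these reasons:
- C9 arrives as CH. The lactone oxygen would have to be brought in later, by oxidation next to two quaternary carbons or by a cationic lactonisation in the presence of the isopropenyl group.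
- C14 arrives as an alkene carbon, and its hydration is biased towards C13.
- C16 arrives as a ketal that needs further steps.
- The diene has no stereocentre, so all facial control rests on the remote tether. In the chosen plan C14 sits next to the diene terminus.

Alternative 2: Ring B is cut at C9=C10 and C7–C8. A Robinson annulation of a 2-propargyl cyclohexane-1,3-dione with a vinyl ketone carrying the propanoate chain (amino-acid-catalysed desymmetrising aldol) gives enedione A2. Deconjugative methylation at C10, reduction at C14 and closure of the C16–C12 bond by a vinyl radical would follow. Each stereocentre is set by well-known diastereoselection. It is not chosen because C5 arrives as a ketone whose conversion into a CH–isopropenyl unit costs several steps, ring C must be re-oxidised to an enone before the bridge can be closed, and C15 needs a late allylic oxidation. The oxidation pattern of carvone supplies C14, C15 and C17 without these adjustments.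

Alternative 3: Ring A is left closed. The intact atisane diketone A3 is built, C3–C4 is cleaved by Baeyer–Villiger oxidation and elimination, and the acid is lactonised onto C9. This follows the likely biogenesis and can draw on decalin chemistry. It is not chosen because a ring is made only to be broken, the Baeyer–Villiger step must distinguish the C3 from the C15 ketone, the acid-promoted opening is expected to give isopropenyl and isopropylidene isomers, and C9 must be oxidised late at a tertiary C–H flanked by two quaternary carbons. In the chosen plan the C9 oxygen is in the dienophile from the start.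

Key step: step 9

## Route

Step 1
Reactants: 1 2-methylcyclohex-2-en-1-one; 2 prop-1-en-2-ylmagnesium bromide
Product: 4 (S)-trimethyl{[2-methyl-3-(prop-1-en-2-yl)cyclohex-1-en-1-yl]oxy}silane, via magnesium enolate 3 (not isolated)
Conditions: 2 (1.2 equiv), CuBr·SMe2 (5 mol %), 1-[2-(diphenylphosphino)ferrocenyl]ethyldicyclohexylphosphine (Josiphos, 6 mol %; the ligand enantiomer that gives (S)-4 is used), t-BuOMe, −78 °C; then TMSCl, Et3N, −78 °C → rt
Reagents that add atoms: chlorotrimethylsilane, C[Si](C)(C)Cl
Why: Copper-catalysed asymmetric conjugate addition of a Grignard reagent to an α-substituted cyclic enone sets C5 under ligand control and forms the C9–C10 enolate regiospecifically; O-silylation stores that regiochemistry.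

Step 2
Reactants: 4 silyl enol ether; 5 methyl acrylate
Product: 7 methyl 3-[(1S,6S)-1-methyl-2-oxo-6-(prop-1-en-2-yl)cyclohexyl]propanoate, via silyl ketene acetal 6 (not isolated)
Conditions: 5 (1.5 equiv), Tf2NH (2 mol %), CH2Cl2, −78 °C; then 1 M HCl, THF, 0 °C
Reagents that add atoms: none
Why: Mukaiyama–Michael addition; allylic strain holds the C5 isopropenyl group pseudo-axial, so the acrylate should add to C10 from the opposite face, placing the chain trans and the methyl cis to isopropenyl as in 28.

Step 3
Reactants: 7 keto ester
Product: 8 methyl 3-[(1S,6S)-1-methyl-2-oxo-6-(prop-1-en-2-yl)cyclohex-3-en-1-yl]propanoate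
Conditions: IBX (2.5 equiv), DMSO/fluorobenzene (1:2), 70 °C
Reagents that add atoms: none
Why: IBX dehydrogenation of a ketone to the enone; C10 is quaternary, so only the C11–C7 side can be desaturated, and isolated alkenes and esters are tolerated.

Step 4
Reactants: 8 enone ester
Product: 9 3-[(1R,3S,4S,6R)-3-methyl-2-oxo-4-(prop-1-en-2-yl)-7-oxabicyclo[4.1.0]heptan-3-yl]propanoic acid
Conditions: 30% H2O2 (3 equiv), LiOH (3 equiv), MeOH/H2O, 0 °C → rt; then 1 M HCl to pH 3
Reagents that add atoms: hydrogen peroxide, OO; lithium hydroxide, [Li+].[OH-]
Why: Weitz–Scheffer epoxidation (hydroperoxide should add to C7 anti to the C5 substituent, as with carvone) runs together with saponification of the methyl ester; the epoxide configuration is erased in step 5.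

Step 5
Reactants: 9 epoxy keto acid
Product: 11 (4S,5S)-4-ethynyl-4-methyl-7-oxo-5-(prop-1-en-2-yl)heptanoic acid, via epoxy tosylhydrazone 10 (not isolated)
Conditions: TsNHNH2 (1.1 equiv), AcOH/CH2Cl2 (1:1), −20 °C → rt
Reagents that add atoms: none
Why: Eschenmoser–Tanabe fragmentation; the epoxy tosylhydrazone cleaves the C7–C11 bond with loss of N2 and sulfinate, turning C9/C11 into the terminal alkyne and C7 into the aldehyde without touching C5 or C10.

Step 6
Reactants: 11 ynal acid
Product: 13 (4S,5R)-5-acetyl-4-ethynyl-4-methyl-7-oxoheptanoic acid, via ozonide 12 (not isolated)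
Conditions: O3 (1.0 equiv), CH2Cl2, −78 °C; then PPh3, −78 °C → rt
Reagents that add atoms: ozone, [O-][O+]=O
Why: Ozonolysis; the electron-rich 1,1-disubstituted alkene should react much faster than the terminal alkyne, and the isopropenyl group is parked as an acetyl group so that it is neither a dienophile in step 9 nor cleaved in step 10.

Step 7
Reactants: 13 acetyl ynal acid
Product: 14 (3R)-3-[(3S)-3-methyl-2-methylidene-6-oxooxan-3-yl]-4-oxopentanal
Conditions: Ph3PAuNTf2 (2 mol %), CH2Cl2, rt
Reagents that add atoms: none
Why: Gold-catalysed 6-exo-dig cycloisomerisation of a 5-alkynoic acid gives the exocyclic enol lactone under neutral conditions; quaternary C10 rules out the endocyclic isomer.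

Step 8
Reactants: 15 (S)-carvone; 14 enol lactone aldehyde
Product: 19 (5R,6E)-2-methyl-6-{(3R)-3-[(3S)-3-methyl-2-methylidene-6-oxooxan-3-yl]-4-oxopentylidene}-5-(prop-1-en-2-yl)cyclohex-2-en-1-one, via lithium dienolate 16 (not isolated), via lithium aldolate 17 (not isolated), via mesylate 18 (not isolated)
Conditions: LDA (1.05 equiv), THF, −78 °C, 15; then 14, −78 °C; then MsCl (1.5 equiv), Et3N (4 equiv), −78 → 0 °C
Reagents that add atoms: none
Why: Aldol condensation; kinetic α′-deprotonation of carvone, addition to the aldehyde (expected to be faster than attack on the ketone or the enol lactone) and E1cB loss of mesylate through the C8 enolate give the cross-conjugated dienone, and the configurations at C7 and C8 are of no consequence.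

Step 9
Reactants: 19 dienone
Product: 22 tetracyclic keto lactone (28 with C16–CH3 in place of C16=CH2 as both C16 epimers and with acetyl at C5 and isopropenyl at C14), via silyl dienol ether 20 (not isolated), via cycloadduct 21 (not isolated)
Conditions: Et3SiH (1.3 equiv), RhCl(PPh3)3 (2 mol %), toluene, 50 °C; filtration through Florisil; 0.005 M in toluene, Et3N (0.1 equiv), BHT, 170 °C, sealed tube; then 1 M HCl, THF, 0 °C
Reagents that add atoms: none
Why: Rhodium-catalysed 1,4-hydrosilylation of the exocyclic s-cis enone puts hydride on C7 and silicon on oxygen, giving the cross-conjugated 2-silyloxydiene C8=C15(OSiEt3)–C16=C12 (20) without base; on heating, 20 undergoes a type 1 intramolecular Diels–Alder reaction with the exocyclic enol lactone C9=C11 as dienophile (closest precedent: thermal intramolecular cycloadditions of 2-silyloxycyclohexa-1,3-dienes with tethered alkenes to bicyclo[2.2.2]octenes with vicinal quaternary carbons). Ring B closes in the fused mode through the four-atom tether C7–C6–C5–C10 (bond C8–C9) and the bicyclo[2.2.2]octene by [4+2] addition across C8 and C12 (bonds C8–C9 and C11–C12); the tether fixes the regiochemistry against the electronic bias of the diene. C8 and C12 are set by the C14 isopropenyl group on the carbon next to the diene terminus, which should make the dienophile add to the opposite face and so place the future acetate syn to the C15–C16 bridge. C9 is set by the endo/exo choice: the small lactone oxygen should sit under the diene and quaternary C10 with its tether point away, which puts oxygen syn to the C15–C16 bridge and cis to C1 as in 28. The tether chirality (C5, C10) is matched with this topography, because it lets ring B form as a chair with the C5 acetyl group equatorial and C20 axial. The step needs chemoselectivity (no second dienophile: the C5 isopropenyl is parked as acetyl and the C14 isopropenyl cannot reach the diene) and hydride regioselectivity (exocyclic over ring enone), the latter being the weaker point. Acidic work-up hydrolyses enol ether 21 to ketone 22, so that the isopropenyl group is the only alkene to meet ozone in step 10.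

Step 10
Reactants: 22 tetracyclic keto lactone
Product: 25 C14 acetate (16,17-dihydro-28 with acetyl at C5 and both C16 epimers), via methoxy hydroperoxide 23 (not isolated), via peracetate 24 (not isolated)
Conditions: O3, CH2Cl2/MeOH (5:1), −78 °C; evaporation; then Ac2O, Et3N, DMAP (cat.), CH2Cl2, 0 °C → rt
Reagents that add atoms: ozone, [O-][O+]=O; methanol, CO
Why: Criegee rearrangement; ozonolysis in methanol gives the α-methoxy hydroperoxide, whose peracetate rearranges with migration of C14 from carbon to oxygen with retention, and C8 being quaternary the new β-acetoxy ketone cannot eliminate.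

Step 11
Reactants: 25 C14 acetate
Product: 26 16,17-dihydrocrotobarin (both C16 epimers)
Conditions: Ph3PCH3Br (1.5 equiv), KOtBu (1.4 equiv), THF, 0 °C; then 25, 0 °C → rt
Reagents that add atoms: methyltriphenylphosphonium bromide, C[P+](c1ccccc1)(c1ccccc1)c1ccccc1.[Br-]
Why: Wittig methylenation; the methyl ketone should react while the C15 ketone, flanked by quaternary C8 and tertiary C16, is left, and base-mediated equilibration keeps the C5 substituent equatorial.

Step 12
Reactants: 26 16,17-dihydrocrotobarin
Product: 28 crotobarin, via silyl enol ether 27 (not isolated)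
Conditions: TMSOTf (1.5 equiv), Et3N (3 equiv), CH2Cl2, 0 °C; solvent exchange; then Pd(OAc)2 (1.1 equiv), MeCN, rt
Reagents that add atoms: none
Why: Soft enolisation of the C15 ketone can only go towards C16, and Saegusa–Ito oxidation of the enol ether must take a methyl hydrogen because C12 is a bridgehead, which gives the α-methylene ketone.

## Compound list

1 | 2-methylcyclohex-2-en-1-one | CC1=CCCCC1=O | starting material
2 | prop-1-en-2-ylmagnesium bromide | CC(=C)[Mg]Br | starting material
3 | bromomagnesium (3S)-2-methyl-3-(prop-1-en-2-yl)cyclohex-1-en-1-olate | CC1=C(O[Mg]Br)CCC[C@H]1C(C)=C | intermediate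
4 | (S)-trimethyl{[2-methyl-3-(prop-1-en-2-yl)cyclohex-1-en-1-yl]oxy}silane | CC1=C(O[Si](C)(C)C)CCC[C@H]1C(C)=C | intermediate
5 | methyl acrylate | C=CC(=O)OC | starting material
6 | methyl trimethylsilyl ketene acetal of 7 (double-bond geometry undefined) | O=C1CCC[C@@H](C(C)=C)[C@]1(C)CC=C(OC)O[Si](C)(C)C | intermediate
7 | methyl 3-[(1S,6S)-1-methyl-2-oxo-6-(prop-1-en-2-yl)cyclohexyl]propanoate | O=C1CCC[C@@H](C(C)=C)[C@]1(C)CCC(=O)OC | intermediate
8 | methyl 3-[(1S,6S)-1-methyl-2-oxo-6-(prop-1-en-2-yl)cyclohex-3-en-1-yl]propanoate | O=C1C=CC[C@@H](C(C)=C)[C@]1(C)CCC(=O)OC | intermediate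
9 | 3-[(1R,3S,4S,6R)-3-methyl-2-oxo-4-(prop-1-en-2-yl)-7-oxabicyclo[4.1.0]heptan-3-yl]propanoic acid | O=C1[C@@H]2O[C@@H]2C[C@@H](C(C)=C)[C@]1(C)CCC(=O)O | intermediate
10 | N-tosylhydrazone of 9 (C=N geometry undefined) | Cc1ccc(cc1)S(=O)(=O)NN=C1[C@@H]2O[C@@H]2C[C@@H](C(C)=C)[C@]1(C)CCC(=O)O | intermediate
11 | (4S,5S)-4-ethynyl-4-methyl-7-oxo-5-(prop-1-en-2-yl)heptanoic acid | O=CC[C@@H](C(C)=C)[C@](C)(CCC(=O)O)C#C | intermediate
12 | ozonide (3-methyl-1,2,4-trioxolan-3-yl in place of isopropenyl) of 11, ring carbon undefined | O=CC[C@@H](C1(C)OCOO1)[C@](C)(CCC(=O)O)C#C | intermediate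
13 | (4S,5R)-5-acetyl-4-ethynyl-4-methyl-7-oxoheptanoic acid | O=CC[C@@H](C(C)=O)[C@](C)(CCC(=O)O)C#C | intermediate
14 | (3R)-3-[(3S)-3-methyl-2-methylidene-6-oxooxan-3-yl]-4-oxopentanal | O=CC[C@@H](C(C)=O)[C@]1(C)CCC(=O)OC1=C | intermediate
15 | (S)-carvone, (5S)-2-methyl-5-(prop-1-en-2-yl)cyclohex-2-en-1-one | CC1=CC[C@@H](CC1=O)C(C)=C | starting material
16 | lithium cross-conjugated dienolate of 15 | CC1=CC[C@@H](C=C1O[Li])C(C)=C | intermediate
17 | lithium aldolate of 15 and 14 (C7 and C8 undefined) | CC1=CC[C@H](C(C)=C)C(C(O[Li])C[C@@H](C(C)=O)[C@]2(C)CCC(=O)OC2=C)C1=O | intermediate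
18 | C7 methanesulfonate of the aldol (C7 and C8 undefined) | CC1=CC[C@H](C(C)=C)C(C(OS(C)(=O)=O)C[C@@H](C(C)=O)[C@]2(C)CCC(=O)OC2=C)C1=O | intermediate
19 | (5R,6E)-2-methyl-6-{(3R)-3-[(3S)-3-methyl-2-methylidene-6-oxooxan-3-yl]-4-oxopentylidene}-5-(prop-1-en-2-yl)cyclohex-2-en-1-one | O=C1C(C)=CC[C@H](C(C)=C)/C1=C\C[C@@H](C(C)=O)[C@]2(C)CCC(=O)OC2=C | intermediate
20 | triethylsilyl dienol ether C8=C15(OSiEt3)–C16=C12 of 7,8-dihydro-19 | CC1=CC[C@H](C(C)=C)C(CC[C@@H](C(C)=O)[C@]2(C)CCC(=O)OC2=C)=C1O[Si](CC)(CC)CC | intermediate
21 | Diels–Alder adduct, triethylsilyl enol ether of 22 | CC1=C(O[Si](CC)(CC)CC)[C@]23CC[C@@H](C(C)=O)[C@]4(C)CCC(=O)O[C@@]42C[C@H]1C[C@@H]3C(C)=C | intermediate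
22 | tetracyclic keto lactone: 28 with C16–CH3 (C16 undefined), acetyl at C5, isopropenyl at C14 | CC1C(=O)[C@]23CC[C@@H](C(C)=O)[C@]4(C)CCC(=O)O[C@@]42C[C@H]1C[C@@H]3C(C)=C | intermediate
23 | α-methoxy hydroperoxide from the C14 isopropenyl group of 22 (ketal carbon and C16 undefined) | CC1C(=O)[C@]23CC[C@@H](C(C)=O)[C@]4(C)CCC(=O)O[C@@]42C[C@H]1C[C@@H]3C(C)(OC)OO | intermediate
24 | peracetate of 23 | CC1C(=O)[C@]23CC[C@@H](C(C)=O)[C@]4(C)CCC(=O)O[C@@]42C[C@H]1C[C@@H]3C(C)(OC)OOC(C)=O | intermediate
25 | C14 acetate: 16,17-dihydro-28 with acetyl at C5 (C16 undefined) | CC1C(=O)[C@]23CC[C@@H](C(C)=O)[C@]4(C)CCC(=O)O[C@@]42C[C@H]1C[C@@H]3OC(C)=O | intermediate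
26 | 16,17-dihydrocrotobarin (C16 undefined) | CC1C(=O)[C@]23CC[C@@H](C(C)=C)[C@]4(C)CCC(=O)O[C@@]42C[C@H]1C[C@@H]3OC(C)=O | intermediate
27 | trimethylsilyl enol ether C15(OSiMe3)=C16 of 26 | CC1=C(O[Si](C)(C)C)[C@]23CC[C@@H](C(C)=C)[C@]4(C)CCC(=O)O[C@@]42C[C@H]1C[C@@H]3OC(C)=O | intermediate
28 | crotobarin | C=C1C(=O)[C@]23CC[C@@H](C(=C)C)[C@]4(C)CCC(=O)O[C@@]42C[C@H]1C[C@@H]3OC(C)=O | target

## Step count and least certain steps

Total step count: 12. Longest linear sequence: 12 steps (1 → 28); (S)-carvone 15 enters at step 8.

**Step 9 (key step).** Three processes can fail.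
- Hydride may be delivered to C12 of the ring enone instead of C7, which gives the wrong dienol ether.
- The cycloaddition may be slow, because the C8–C9 bond joins two fully substituted carbons next to quaternary C10. A [1,5]-hydrogen shift in the diene or desilylation may then overtake it.
- Endo/exo or facial selectivity may be poor.

The fallback replaces the dienophile by the sterically undemanding terminal alkyne and forms the C9–O bond afterwards. It sets out from 13 and comes back at 22. Acid 13 is esterified with TMSCHN2 to methyl (4S,5R)-5-acetyl-4-ethynyl-4-methyl-7-oxoheptanoate F1. Aldol condensation with 15 as in step 8 gives the alkynyl dienone F2. Hydrosilylation as in step 9 gives the alkynyl silyl dienol ether F3. Heating, kept below the onset of Alder–Rickert fragmentation, gives the bicyclo[2.2.2]octadiene ester F4. LiOH and then dilute acid hydrolyse the ester and the enol ether to the Δ9(11) keto acid F5. Iodolactonisation (I2, NaHCO3, MeCN) closes the lactone at C9 from the face of the C1 chain to give the 11-iodo lactone F6. Bu3SnH/AIBN removes iodine and gives 22. If only the hydride regiochemistry fails, a reductant that needs a six-membered transition state (catecholborane, or HSiCl3 with a phosphine oxide) should react with the s-cis exocyclic enone only.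

**Step 1.** Enantioselectivity may be low, because an alkenyl Grignard reagent and an α-substituted enone give poor face discrimination and a fast uncatalysed background addition. The fallback is a classical resolution. It sets out from 1 and 2 and comes back at 7. Steps 1 and 2 are run without the chiral ligand to give racemic 7. Saponification gives 3-[(1S,6S)-1-methyl-2-oxo-6-(prop-1-en-2-yl)cyclohexyl]propanoic acid F7 as the racemate. The (1S,6S)-acid is crystallised as its 1-phenylethylammonium salt F8 (with whichever amine enantiomer makes this the less soluble salt), liberated with dilute acid and re-esterified with TMSCHN2 to enantiopure 7.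

**Step 8.** The lithium dienolate may transfer a proton to, or attack, the methyl ketone or the enol lactone. The γ-keto aldolate may close to a lactol, which diverts the mesylation. The methyl ketone may add intramolecularly to the new enone. The fallback is a Horner–Wadsworth–Emmons union that avoids aldolate and elimination. It sets out from 15 and comes back at 19. LDA and ClP(O)(OEt)2 give the diethyl dienyl phosphate F9. A second equivalent of LDA induces the 1,3-phosphoryl shift from oxygen to C8 and gives the β-keto phosphonate F10. Olefination of 14 with F10 (LiCl, iPr2NEt, MeCN) gives 19 directly.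

**Step 11.** The C15 ketone may be methylenated as well, and the basic ylide may cleave the acetate. The fallback uses the selectivity of enolisation instead of that of carbonyl addition. It sets out from 25 and comes back at 26. KHMDS and PhNTf2 at −78 °C deprotonate the unhindered acetyl methyl group and give the enol triflate F11. Stille coupling with Me4Sn (Pd(PPh3)4, LiCl, THF) gives 26.

## Further compounds

F1 | step 9 | methyl (4S,5R)-5-acetyl-4-ethynyl-4-methyl-7-oxoheptanoate | O=CC[C@@H](C(C)=O)[C@](C)(CCC(=O)OC)C#C
F2 | step 9 | alkynyl dienone, (E)-aldol condensation product of 15 and F1 | O=C1C(C)=CC[C@H](C(C)=C)/C1=C\C[C@@H](C(C)=O)[C@](C)(CCC(=O)OC)C#C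
F3 | step 9 | triethylsilyl dienol ether of 7,8-dihydro-F2 | CC1=CC[C@H](C(C)=C)C(CC[C@@H](C(C)=O)[C@](C)(CCC(=O)OC)C#C)=C1O[Si](CC)(CC)CC
F4 | step 9 | bicyclo[2.2.2]octadiene ester, alkyne Diels–Alder adduct of F3 | CC1=C(O[Si](CC)(CC)CC)[C@]23CC[C@@H](C(C)=O)[C@](C)(CCC(=O)OC)C2=C[C@H]1C[C@@H]3C(C)=C
F5 | step 9 | Δ9(11) keto acid from F4 (C16 undefined) | CC1C(=O)[C@]23CC[C@@H](C(C)=O)[C@](C)(CCC(=O)O)C2=C[C@H]1C[C@@H]3C(C)=C
F6 | step 9 | 11-iodo derivative of 22 (iodine anti to the lactone oxygen; C16 undefined) | CC1C(=O)[C@]23CC[C@@H](C(C)=O)[C@]4(C)CCC(=O)O[C@@]42[C@@H](I)[C@H]1C[C@@H]3C(C)=C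
F7 | step 1 | 3-[(1S,6S)-1-methyl-2-oxo-6-(prop-1-en-2-yl)cyclohexyl]propanoic acid | O=C1CCC[C@@H](C(C)=C)[C@]1(C)CCC(=O)O
F8 | step 1 | 1-phenylethylammonium salt of F7 (one amine enantiomer, drawn without its configuration) | O=C1CCC[C@@H](C(C)=C)[C@]1(C)CCC(=O)[O-].CC([NH3+])c1ccccc1
F9 | step 8 | diethyl dienyl phosphate of 15 | CC1=CC[C@@H](C=C1OP(=O)(OCC)OCC)C(C)=C
F10 | step 8 | diethyl β-keto phosphonate, carvone with P(O)(OEt)2 at C8 (C8 undefined) | CC1=CC[C@H](C(C)=C)C(P(=O)(OCC)OCC)C1=O
F11 | step 11 | enol triflate of the C5 acetyl group of 25 (C16 undefined) | CC1C(=O)[C@]23CC[C@@H](C(=C)OS(=O)(=O)C(F)(F)F)[C@]4(C)CCC(=O)O[C@@]42C[C@H]1C[C@@H]3OC(C)=O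
A1 | alternative 1 | masked ortho-benzoquinone with tethered vinyl group | COC1(OC)C=CC=C(CC[C@@H](C(C)=C)[C@](C)(CCC(=O)OC)C=C)C1=O
A2 | alternative 2 | Robinson annulation enedione with angular propargyl group at C8 | C#CC[C@]12CCC(=O)C(CCC(=O)OC)=C1CCCC2=O
A3 | alternative 3 | intact atisane: 14-acetoxy-atis-16-ene-3,15-dione | C=C1C(=O)[C@]23CC[C@H]4C(C)(C)C(=O)CC[C@]4(C)[C@H]2C[C@H]1C[C@@H]3OC(C)=O
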